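The synthesis rests on the cyclobutane C4–C5–C11–C10, which is bridged across both diagonals (C6–C9 and C1–C3; numbering below). C11 is bonded to both ends (C10, C5) of the allylic unit C10–C4=C5 of a cycloheptene and carries acyl carbon C1. A C11 carbene on quaternary C10 therefore cyclopropanates C4=C5. Isopropenyl copper (C3) then cleaves the sacrificial C4–C11 bond of the acyl bicyclobutane in the same flask. Bonds C11–C5 and C3–C4 and the bicyclo[4.1.1]octane arise in one operation. The precursor is an enantiopure cycloheptenyl diazoacetate with a C7 ketal. An epimerising aldol closure, carbonyl transposition and methyl cuprate then build C1–C3; C7–C9 are oxidised last.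

Key step: step 8

Conventions: the perimeter is numbered C1 (ketone), C2, C3 (Me), C4, C5, C6 (Me2), C7 (OAng), C8 (OH), C9 (OAng), C10 (Me), C11, back to C1, with cross bonds C4–C10 and C5–C11. On C4 and C11, "endo" means pointing toward the C6–C9 bridge and "exo" means away from it. The faces of the C1–C3 bridge are called "C5 side" and "C10 side". The faces of the C6–C9 bridge are called "C4 side" and "C11 side".

Assumption: nucleophiles open acceptor bicyclobutanes at the rear lobe of the central bond, so 15 is drawn with isopropenyl endo on C4 and, after exo protonation, the ester endo on C11; both centres are equilibrated in step 11, so the route does not depend on this assignment.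

Step 1
Reactants: 1 cycloheptane-1,3-dione
Product: 2 2,2-dimethylcycloheptane-1,3-dione
Conditions: MeI (excess), K2CO3, acetone, reflux
Reagents that add atoms: iodomethane, CI
Why: Double C-alkylation of a β-diketone enolate; the little-enolised seven-membered dione should C-methylate twice and so install the C6 gem-dimethyl group.

Step 2
Reactants: 2 2,2-dimethylcycloheptane-1,3-dione
Product: 3 6,6-dimethyl-1,4-dioxaspiro[4.6]undecan-7-one (ketal carbon = C7, ketone = C5)
Conditions: HOCH2CH2OH (1.1 equiv), p-TsOH (cat.), benzene, reflux, Dean–Stark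
Reagents that add atoms: ethylene glycol, OCCO
Why: Acid-catalysed ketalisation of one of two equivalent carbonyls, the second being slowed by the crowded C6; the ketal leaves C7 without a hydrogen or a free carbonyl for the carbene step.

Step 3
Reactants: 3 6,6-dimethyl-1,4-dioxaspiro[4.6]undecan-7-one
Product: 4 6,6-dimethyl-1,4-dioxaspiro[4.6]undec-8-en-7-one (C4=C10 enone)
Conditions: LDA, THF, −78 °C; then PhS(Cl)=N-t-Bu, −78 °C
Reagents that add atoms: none
Why: Mukaiyama dehydrogenation; the ketone can enolise only toward C4 because C6 is quaternary, and the C4 sulfilimine undergoes syn elimination at low temperature.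

Step 4
Reactants: 4 6,6-dimethyl-1,4-dioxaspiro[4.6]undec-8-en-7-one
Product: 6 6,6,9-trimethyl-1,4-dioxaspiro[4.6]undec-8-en-7-one (β-methyl enone, methyl on C10), via lithium enolate 5 (not isolated)
Conditions: Me2CuLi (MeLi, CuI), Et2O, −78 to −40 °C; then PhS(Cl)=N-t-Bu (excess), −78 °C
Reagents that add atoms: lithium dimethylcuprate, [Li+].C[Cu-]C
Why: One-pot β-substitution of an enone; Gilman conjugate addition places the C10 methyl and the regiodefined enolate is dehydrogenated by the Mukaiyama reagent, which erases the transient C10 stereocentre.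

Step 5
Reactants: 6 6,6,9-trimethyl-1,4-dioxaspiro[4.6]undec-8-en-7-one
Product: 7 (7R)-6,6,9-trimethyl-1,4-dioxaspiro[4.6]undec-8-en-7-ol (C5 carbinol, R)
Conditions: (S)-Me-CBS (15 mol %), BH3·SMe2, THF, −20 °C; MeOH, aqueous work-up
Reagents that add atoms: none
Why: Corey–Bakshi–Shibata reduction; with quaternary C6 as the large group and vinylic C4 as the small group, the (S)-catalyst should set C5 as R by reagent control.

Step 6
Reactants: 7 (7R)-6,6,9-trimethyl-1,4-dioxaspiro[4.6]undec-8-en-7-ol
Product: 9 methyl 2-[(9S)-6,6,9-trimethyl-1,4-dioxaspiro[4.6]undec-7-en-9-yl]acetate, via mixed ketene acetal 8 (not isolated)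
Conditions: MeC(OMe)3 (excess), EtCO2H (cat.), 140 °C, MeOH distilled off
Reagents that add atoms: trimethyl orthoacetate, CC(OC)(OC)OC
Why: Johnson orthoester Claisen rearrangement; the suprafacial [3,3] shift bonds C11 to C10 on the ring face that carried the C5–O bond, which sets quaternary C10, moves the alkene to C4=C5 and gives the methyl ester directly.

Step 7
Reactants: 9 methyl 2-[(9S)-6,6,9-trimethyl-1,4-dioxaspiro[4.6]undec-7-en-9-yl]acetate
Product: 11 methyl 2-diazo-2-[(9R)-6,6,9-trimethyl-1,4-dioxaspiro[4.6]undec-7-en-9-yl]acetate, via α-trifluoroacetyl ester 10 (not isolated)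
Conditions: LDA, THF, −78 °C; CF3CO2CH2CF3; dilute HCl wash; then p-ABSA, Et3N, MeCN, rt
Reagents that add atoms: 4-acetamidobenzenesulfonyl azide, CC(=O)Nc1ccc(cc1)S(=O)(=O)N=[N+]=[N-]; 2,2,2-trifluoroethyl trifluoroacetate, FC(F)(F)COC(=O)C(F)(F)F (atoms only in 10)
Why: Deacylative Regitz diazo transfer; the weakly acidic ester is activated as its trifluoroacetyl derivative, which takes up N2 and passes the acyl group to the sulfonamide, while C10 is untouched (the descriptor changes by priority only).

Step 8
Reactants: 11 methyl 2-diazo-2-[(9R)-6,6,9-trimethyl-1,4-dioxaspiro[4.6]undec-7-en-9-yl]acetate; 12 isopropenylmagnesium bromide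
Product: 15 methyl 4,4-(ethylenedioxy)-1,5,5-trimethyl-8-(prop-1-en-2-yl)bicyclo[4.1.1]octane-7-carboxylate (isopropenyl on C4 endo, ester on C11 endo), via bicyclobutane 13 (not isolated), via bromomagnesium ester enolate 14 (not isolated)
Conditions: Rh2(oct)4 (1 mol %), toluene, −78 to 0 °C; then THF, CuBr·SMe2 (0.3 equiv), PBu3 (0.6 equiv), 12 (slow addition), −40 to 0 °C; aq NH4Cl, −78 °C
Reagents that add atoms: none
Why: Rh(II) expels N2 from 11 and the acceptor carbene at C11 adds in a concerted [2+1] fashion to the neighbouring C4=C5 to give acyl bicyclobutane 13, whose central C4–C11 bond, a homo-Michael acceptor, is cleaved at C4 by the isopropenylcopper species to give ester enolate 14, which is protonated on quenching. The closest known reaction type is the Rh(II)-catalysed intramolecular bicyclobutanation of 2-diazopent-4-enoates followed in the same flask by copper-catalysed homoconjugate Grignard addition, and isopropenyl cuprates are known to open acceptor-substituted bicyclobutanes. The one ring that remains, cyclobutane C4–C5–C11–C10 (which turns the cycloheptene into the bicyclo[4.1.1]octane), thus comes from a three-membered [2+1] closure followed by σ-bond cleavage and not from a 4-exo closure. C5 is controlled by quaternary C10, because the one-atom tether lets the carbene reach only the alkene face on which it sits and the cis ring alkene forces C6 and C9 into the endo positions of 13. C4 is controlled stereoelectronically, since copper attacks the rear lobe of the C4–C11 bond (inversion at C4, isopropenyl endo, H exo), and C11 by protonation of 14 from the open exo face (ester endo); both are opposite to the target, but both become α-carbonyl centres and are equilibrated in step 11. The step needs carbene chemoselectivity, secured because C10 carries no hydrogen for a 1,2-shift and C6 and ketal carbon C7 offer no C–H for 1,5-insertion, and it needs attack at C4 and not at the ester carbonyl, secured by copper catalysis with slow Grignard addition and by the neopentyl bridgehead position of the ester.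

Step 9
Reactants: 15 bicyclo[4.1.1]octane ester
Product: 16 the corresponding C1 aldehyde (CHO on C11 endo, isopropenyl on C4 endo)
Conditions: DIBAL-H (1.1 equiv), toluene, −78 °C; Rochelle salt
Reagents that add atoms: none
Why: Partial ester reduction; the aluminium hemiacetal of the hindered ester should persist at −78 °C and collapse to the aldehyde only on work-up, with ketal and alkene inert.

Step 10
Reactants: 16 C1 aldehyde
Product: 17 keto aldehyde (acetyl on C4 endo, CHO on C11 endo)
Conditions: O3, CH2Cl2, −78 °C (indicator dye); Me2S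
Reagents that add atoms: ozone, [O-][O+]=O
Why: Ozonolysis of the only C=C gives the C3 methyl ketone, whose CH3 becomes C2 and whose carbonyl makes C4–H acidic.

Step 11
Reactants: 17 keto aldehyde (endo,endo)
Product: 19 tricyclic enone with C3=O and C1=C2 (12-norlongipin-1-en-3-one 7-ethylene ketal), via exo,exo keto aldehyde 18 (not isolated)
Conditions: KOH, MeOH, 50 °C, 0.01 M
Reagents that add atoms: none
Why: Intramolecular aldol condensation under equilibrating conditions; base epimerises C11 (α to CHO) and C4 (α to the ketone, as acetylcyclobutanes are known to epimerise), only exo,exo isomer 18 can bring the methyl ketone enolate (C2) to C1, and E1cB dehydration drains the mixture into the non-enolisable enone, which fixes C4 and C11 as bridgeheads with the target configuration.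

Step 12
Reactants: 19 tricyclic enone
Product: 20 1,2-epoxy ketone (oxirane oxygen on the C5 side)
Conditions: 30 % H2O2, NaOH, MeOH, 0 °C
Reagents that add atoms: hydrogen peroxide, OO
Why: Weitz–Scheffer epoxidation; hydroperoxide adds to C1 from the C5 side because the C10 methyl overhangs the other face of the bicyclo[3.1.1]heptenone, as in verbenone.

Step 13
Reactants: 20 1,2-epoxy ketone
Product: 21 allylic alcohol (C1–OH on the C5 side, C2=C3)
Conditions: N2H4·H2O, AcOH (cat.), MeOH, 0 °C to rt
Reagents that add atoms: none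
Why: Wharton transposition; the epoxy hydrazone fragments with loss of N2, leaving oxygen on C1 and the alkene at C2=C3, and the C1–O bond of the epoxide is retained.

Step 14
Reactants: 21 allylic alcohol
Product: 22 enone with C1=O and C2=C3 (12-norlongipin-2-en-1-one 7-ethylene ketal)
Conditions: Dess–Martin periodinane, CH2Cl2, rt
Reagents that add atoms: none
Why: Dess–Martin oxidation of an unhindered allylic alcohol under conditions that spare the ketal.

Step 15
Reactants: 22 enone
Product: 23 longipinane-1,7-dione 7-ethylene ketal (C3 methyl on the C5 side)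
Conditions: Me2CuLi (MeLi, CuI), Et2O, −78 to −30 °C; aq NH4Cl
Reagents that add atoms: lithium dimethylcuprate, [Li+].C[Cu-]C
Why: Gilman conjugate addition; methyl reaches C3 from the open C5 side, anti to the C10 methyl (as cuprates add to apoverbenone), which sets C3 as in the target, whereas delivery of hydrogen to a 3-methyl enone from that same face would give the epimer.

Step 16
Reactants: 23 7-ketal
Product: 24 longipinane-1,7-dione
Conditions: 1 M HCl, THF, 40 °C
Reagents that add atoms: water, O
Why: Acid-catalysed ketal hydrolysis; C4 and C11 are bridgeheads and C3 is β to the ketone, so no stereocentre can epimerise.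

Step 17
Reactants: 24 longipinane-1,7-dione
Product: 25 longipinane-1,7-dione 1-ethylene ketal
Conditions: TMSOCH2CH2OTMS (1.1 equiv), TMSOTf (5 mol %), CH2Cl2, −78 to −30 °C; pyridine
Reagents that add atoms: 1,2-bis(trimethylsilyloxy)ethane, C[Si](C)(C)OCCO[Si](C)(C)C
Why: Noyori ketalisation under kinetic control; the C1 carbonyl (flanked by CH and CH2) should react at low temperature while the neopentyl C7 carbonyl does not, so that only C7 can enolise in step 18 and be reduced in step 19.

Step 18
Reactants: 25 1-ketal
Product: 26 longipin-8-ene-1,7-dione 1-ethylene ketal (C7 enone)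
Conditions: LDA, THF, −78 °C; then PhS(Cl)=N-t-Bu, −78 °C
Reagents that add atoms: none
Why: Mukaiyama dehydrogenation; C8 is the only enolisable position and quaternary C10 prevents further unsaturation.

Step 19
Reactants: 26 C7 enone
Product: 27 7-hydroxylongipin-8-en-1-one 1-ethylene ketal (7-OH on the C4 side, 7R)
Conditions: (S)-Me-CBS (20 mol %), BH3·SMe2, THF, −20 °C; MeOH, aqueous work-up
Reagents that add atoms: none
Why: Corey–Bakshi–Shibata reduction; the two faces of the C6–C9 bridge are nearly equivalent, so C7 is set by the catalyst with the same large (C6) and small (vinyl C8) pattern as in step 5.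

Step 20
Reactants: 27 allylic alcohol
Product: 28 7,8,9-trihydroxylongipinan-1-one 1-ethylene ketal (7-OH on the C4 side; 8-OH and 9-OH on the C11 side)
Conditions: OsO4 (5 mol %), NMO, acetone/H2O, rt
Reagents that add atoms: N-methylmorpholine N-oxide, C[N+]1([O-])CCOCC1; water, O
Why: Upjohn dihydroxylation; syn addition on the face anti to the allylic C7 oxygen (the usual sense for allylic alcohols) sets C8 and C9 cis to each other and trans to C7–OH.

Step 21
Reactants: 28 triol
Product: 29 8-O-TBS ether of 28
Conditions: TBSCl (1.05 equiv), imidazole, DMF, 0 °C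
Reagents that add atoms: tert-butyldimethylsilyl chloride, CC(C)(C)[Si](C)(C)Cl
Why: Sterically controlled monosilylation; C8–OH lies between two CH carbons while C7–OH and C9–OH are neopentyl (next to C6 and C10).

Step 22
Reactants: 29 8-O-TBS diol; 30 angelic acid
Product: 32 7,9-di-O-angeloyl-8-O-TBS derivative (1-ethylene ketal), via angelic 2,4,6-trichlorobenzoic anhydride 31 (not isolated)
Conditions: 30 (excess), 2,4,6-Cl3C6H2COCl, Et3N, toluene, rt; then 29, 80 °C (no DMAP)
Reagents that add atoms: 2,4,6-trichlorobenzoyl chloride, O=C(Cl)c1c(Cl)cc(Cl)cc1Cl (atoms only in 31)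
Why: Yamaguchi-type mixed-anhydride acylation; omitting a nucleophilic catalyst avoids Z to E isomerisation, both esters form in one operation, and the carbinol stereocentres are untouched.

Step 23
Reactants: 32 protected diangelate
Product: 33 target, 7,9-diangeloyloxy-8-hydroxylongipinan-1-one
Conditions: 48 % aq HF, MeCN, 0 °C to rt
Reagents that add atoms: water, O
Why: Acidic global deprotection; fluoride cleaves the silyl ether and the aqueous acid hydrolyses the C1 ketal under conditions too mild for angelate isomerisation or acyl migration.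

Compound list
1 | cycloheptane-1,3-dione | O=C1CCCCC(=O)C1 | starting material
2 | 2,2-dimethylcycloheptane-1,3-dione | O=C1CCCCC(=O)C1(C)C | intermediate
3 | 6,6-dimethyl-1,4-dioxaspiro[4.6]undecan-7-one | O=C1CCCCC2(OCCO2)C1(C)C | intermediate
4 | 6,6-dimethyl-1,4-dioxaspiro[4.6]undec-8-en-7-one | O=C1C=CCCC2(OCCO2)C1(C)C | intermediate
5 | lithium 6,6,9-trimethyl-1,4-dioxaspiro[4.6]undec-7-en-7-olate (racemic at C10) | [Li+].[O-]C1=CC(C)CCC2(OCCO2)C1(C)C | intermediate
6 | 6,6,9-trimethyl-1,4-dioxaspiro[4.6]undec-8-en-7-one | O=C1C=C(C)CCC2(OCCO2)C1(C)C | intermediate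
7 | (7R)-6,6,9-trimethyl-1,4-dioxaspiro[4.6]undec-8-en-7-ol | O[C@@H]1C=C(C)CCC2(OCCO2)C1(C)C | intermediate
8 | mixed methyl ketene acetal of 7 | C=C(OC)O[C@@H]1C=C(C)CCC2(OCCO2)C1(C)C | intermediate
9 | methyl 2-[(9S)-6,6,9-trimethyl-1,4-dioxaspiro[4.6]undec-7-en-9-yl]acetate | COC(=O)C[C@@]1(C)C=CC(C)(C)C2(OCCO2)CC1 | intermediate
10 | α-trifluoroacetyl derivative of 9 (C10 as in 9, C11 unassigned) | COC(=O)C(C(=O)C(F)(F)F)[C@@]1(C)C=CC(C)(C)C2(OCCO2)CC1 | intermediate
11 | methyl 2-diazo-2-[(9R)-6,6,9-trimethyl-1,4-dioxaspiro[4.6]undec-7-en-9-yl]acetate | COC(=O)C(=[N+]=[N-])[C@@]1(C)C=CC(C)(C)C2(OCCO2)CC1 | intermediate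
12 | isopropenylmagnesium bromide | CC(=C)[Mg]Br | starting material
13 | methyl 5,5-(ethylenedioxy)-2,6,6-trimethyltricyclo[5.1.0.0^2,8]octane-1-carboxylate (central bond C4–C11; C6 and C9 endo on wing carbons C5 and C10) | C15(OCCO5)CC[C@]2(C)[C@@H]3[C@H](C1(C)C)[C@]23C(=O)OC | intermediate
14 | bromomagnesium ester enolate (C11 trigonal, isopropenyl on C4 endo) | C15(OCCO5)CC[C@]2(C)[C@H](C(C)=C)[C@@H](C2=C(OC)O[Mg]Br)C1(C)C | intermediate
15 | methyl 4,4-(ethylenedioxy)-1,5,5-trimethyl-8-(prop-1-en-2-yl)bicyclo[4.1.1]octane-7-carboxylate (C4 endo, C11 endo) | C15(OCCO5)CC[C@]2(C)[C@H](C(C)=C)[C@@H]([C@@H]2C(=O)OC)C1(C)C | intermediate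
16 | C1 aldehyde (CHO endo, isopropenyl endo) | C15(OCCO5)CC[C@]2(C)[C@H](C(C)=C)[C@@H]([C@@H]2C=O)C1(C)C | intermediate
17 | keto aldehyde, endo,endo | C15(OCCO5)CC[C@]2(C)[C@H](C(C)=O)[C@@H]([C@@H]2C=O)C1(C)C | intermediate
18 | keto aldehyde, exo,exo | C15(OCCO5)CC[C@]2(C)[C@@H](C(C)=O)[C@@H]([C@H]2C=O)C1(C)C | intermediate
19 | 12-norlongipin-1-en-3-one 7-ethylene ketal | C15(OCCO5)CC[C@]2(C)[C@@H]3[C@@H]([C@H]2C=CC3=O)C1(C)C | intermediate
20 | 1,2-epoxide of 19 (oxygen on the C5 side) | C15(OCCO5)CC[C@]2(C)[C@@H]3[C@@H]([C@H]2[C@H]4O[C@H]4C3=O)C1(C)C | intermediate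
21 | 12-norlongipin-2-en-1-ol 7-ethylene ketal (OH on the C5 side) | C15(OCCO5)CC[C@]2(C)[C@@H]3[C@@H]([C@H]2[C@@H](O)C=C3)C1(C)C | intermediate
22 | 12-norlongipin-2-en-1-one 7-ethylene ketal | C15(OCCO5)CC[C@]2(C)[C@@H]3[C@@H]([C@H]2C(=O)C=C3)C1(C)C | intermediate
23 | longipinane-1,7-dione 7-ethylene ketal (C3 methyl on the C5 side) | C15(OCCO5)CC[C@]2(C)[C@@H]3[C@@H]([C@H]2C(=O)C[C@H]3C)C1(C)C | intermediate
24 | longipinane-1,7-dione | O=C1CC[C@]2(C)[C@@H]3[C@@H]([C@H]2C(=O)C[C@H]3C)C1(C)C | intermediate
25 | longipinane-1,7-dione 1-ethylene ketal | O=C1CC[C@]2(C)[C@@H]3[C@@H]([C@H]2C4(OCCO4)C[C@H]3C)C1(C)C | intermediate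
26 | longipin-8-ene-1,7-dione 1-ethylene ketal | O=C1C=C[C@]2(C)[C@@H]3[C@@H]([C@H]2C4(OCCO4)C[C@H]3C)C1(C)C | intermediate
27 | 7-hydroxylongipin-8-en-1-one 1-ethylene ketal (7-OH on the C4 side) | O[C@@H]1C=C[C@]2(C)[C@@H]3[C@@H]([C@H]2C4(OCCO4)C[C@H]3C)C1(C)C | intermediate
28 | 7,8,9-trihydroxylongipinan-1-one 1-ethylene ketal | O[C@@H]1[C@@H](O)[C@@H](O)[C@]2(C)[C@@H]3[C@@H]([C@H]2C4(OCCO4)C[C@H]3C)C1(C)C | intermediate
29 | 8-O-TBS ether of 28 | O[C@@H]1[C@@H](O[Si](C)(C)C(C)(C)C)[C@@H](O)[C@]2(C)[C@@H]3[C@@H]([C@H]2C4(OCCO4)C[C@H]3C)C1(C)C | intermediate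
30 | angelic acid, (Z)-2-methylbut-2-enoic acid | C/C=C(/C)C(=O)O | starting material
31 | angelic 2,4,6-trichlorobenzoic anhydride | C/C=C(/C)C(=O)OC(=O)c1c(Cl)cc(Cl)cc1Cl | intermediate
32 | 7,9-di-O-angeloyl-8-O-TBS-longipinan-1-one 1-ethylene ketal | C/C=C(/C)C(=O)O[C@@H]1[C@@H](O[Si](C)(C)C(C)(C)C)[C@@H](OC(=O)/C(C)=C\C)[C@]2(C)[C@@H]3[C@@H]([C@H]2C4(OCCO4)C[C@H]3C)C1(C)C | intermediate
33 | 7,9-diangeloyloxy-8-hydroxylongipinan-1-one | C/C=C(/C)C(=O)O[C@@H]1[C@@H](O)[C@@H](OC(=O)/C(C)=C\C)[C@]2(C)[C@@H]3[C@@H]([C@H]2C(=O)C[C@H]3C)C1(C)C | target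

Total steps: 23. Longest linear sequence: 23 steps (from 1).

Steps most likely to fail

1. Step 8.
- **Risk:** C4=C5 lies between two quaternary carbons. The carbene may therefore be diverted to a ketal oxygen (six-membered oxonium ylide) or to azine or dimer formation. The bulky copper reagent may also open the central bond too slowly and allow attack at the ester carbonyl.
- **Fallback:** an anionic construction of the same bicyclobutane, without a carbene, sets out from 9. mCPBA should epoxidise the face anti to the acetate arm to give the 4,5-epoxide F1. KHMDS then opens it by 3-exo-tet attack of the ester enolate at C4 (bond C11–C4) to give the cyclopropyl carbinol F2. MsCl/Et3N gives the mesylate F3. A second deprotonation at C11 with LDA displaces the mesylate at C5 with inversion (bond C11–C5). This is the double 3-exo-tet route known for acceptor-substituted bicyclobutanes. It delivers 13, which is opened with 12 under copper catalysis, and the route is rejoined at 15.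

2. Step 11.
- **Risk:** enolisation of the cyclobutyl ketone at C4 may be too slow. The exo,exo isomer is then hardly populated, and the aldehyde is lost to intermolecular condensation before ring closure.
- **Fallback:** trap the exo,exo arrangement covalently before the C–C bond is made, setting out from 15. Ozonolysis gives the keto ester F4 and KOH/MeOH gives the keto acid F5. Ac2O/NaOAc at reflux epimerises C11 through the mixed anhydride and C4 through the enol. It should trap the only isomer that can cyclise as the bridged enol lactone F6. DIBAL-H at −78 °C then releases 18 directly, and brief K2CO3/MeOH closes it to 19.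

3. Step 22.
- **Risk:** double acylation of two neopentyl carbinols that flank a silyl ether may be sluggish. Prolonged heating may then cause Z to E isomerisation of the angelate or silyl migration.
- **Fallback:** build the Z-alkene on the ester, setting out from 29. 2-[Bis(2,2,2-trifluoroethoxy)phosphoryl]propanoic acid with DCC/DMAP should acylate both hydroxyls to give the bis(phosphonopropionate) F7. Still–Gennari olefination (KHMDS, 18-crown-6, acetaldehyde, −78 °C) then forms both Z-trisubstituted alkenes and rejoins the route at 32.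

Further compounds
F1 | step 8 | 4,5-epoxide of 9 (oxygen anti to the CH2CO2Me arm) | COC(=O)C[C@@]1(C)[C@@H]2O[C@@H]2C(C)(C)C3(OCCO3)CC1
F2 | step 8 | cyclopropyl carbinol (bond C11–C4 formed, C5–OH, ester exo on the cyclopropane) | C15(OCCO5)CC[C@]2(C)[C@@H]([C@H]2C(=O)OC)[C@H](O)C1(C)C
F3 | step 8 | C5 mesylate of F2 | C15(OCCO5)CC[C@]2(C)[C@@H]([C@H]2C(=O)OC)[C@H](OS(C)(=O)=O)C1(C)C
F4 | step 11 | keto ester (acetyl on C4 endo, ester on C11 endo) | C15(OCCO5)CC[C@]2(C)[C@H](C(C)=O)[C@@H]([C@@H]2C(=O)OC)C1(C)C
F5 | step 11 | keto acid from F4 | C15(OCCO5)CC[C@]2(C)[C@H](C(C)=O)[C@@H]([C@@H]2C(=O)O)C1(C)C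
F6 | step 11 | bridged enol lactone (C1(=O)–O–C3(=CH2), both links exo) | C15(OCCO5)CC[C@]2(C)[C@@H]3[C@@H]([C@H]2C(=O)OC3=C)C1(C)C
F7 | step 22 | 7,9-bis[2-(bis(2,2,2-trifluoroethoxy)phosphoryl)propanoate] of 29 (phosphonate α-carbons unassigned) | CC(P(=O)(OCC(F)(F)F)OCC(F)(F)F)C(=O)O[C@@H]1[C@@H](O[Si](C)(C)C(C)(C)C)[C@@H](OC(=O)C(C)P(=O)(OCC(F)(F)F)OCC(F)(F)F)[C@]2(C)[C@@H]3[C@@H]([C@H]2C4(OCCO4)C[C@H]3C)C1(C)C
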